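**Strategy.** The pyranone ring (O1–C2–C3–C4–C4a–C8a) is not closed at size six. The route exploits that its only stereocentre, the quaternary spiro carbon C3, lies between the C4 ketone and the O1–C2H2 group: this is the pattern left when one carbon is inserted into the C2–C3 bond of a benzofuran-3-ol. C3 is therefore delivered, already carrying the four-membered ring, as a benzocyclobutenylidene by chiral Rh(II) catalysis to a flat 3-silyloxybenzofuran; acid opening of the siloxycyclopropane at the old furan bond then widens the furan to the 4-chromanone. One flask gives dearomatisation, spiro-annulation, stereocentre and ring expansion.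

Key step: step 4

Assumption: Rh2(S-PTAD)4 is taken to deliver the carbene to the benzofuran face drawn in 10 (if the sense is opposite, Rh2(R-PTAD)4 is used with no other change); the C=N geometry of 6 is immaterial, since both isomers give the same diazo compound 9.

**Step 1**
Reactants: 1 4-bromo-1,2-dimethoxybenzene; 2 1,1-dimethoxyethene
Product: 5 4,5-dimethoxybicyclo[4.2.0]octa-1,3,5-trien-7-one, via 3,4-dimethoxybenzyne 3 (not isolated), via dimethyl ketal 4 (not isolated)
Conditions: NaNH2, THF, reflux; then 1 M HCl, THF–H2O, rt
Reagents that add atoms: water (O)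
Why: Aryne [2+2] cycloaddition with a ketene acetal: amide removes the proton flanked by Br and OMe, loss of bromide gives the 3-alkoxy aryne, the nucleophilic CH2 of the acetal adds at the aryne carbon remote from OMe so that the acetal carbon ends next to the methoxy-bearing carbon, and aqueous acid unmasks the ketone.

**Step 2**
Reactants: 5 4,5-dimethoxybicyclo[4.2.0]octa-1,3,5-trien-7-one
Product: 6 N'-(4,5-dimethoxybicyclo[4.2.0]octa-1,3,5-trien-7-ylidene)-2-(trifluoromethyl)benzenesulfonohydrazide
Conditions: 2-(CF3)C6H4SO2NHNH2, MeOH, rt
Reagents that add atoms: 2-(trifluoromethyl)benzenesulfonohydrazide (NNS(=O)(=O)c1ccccc1C(F)(F)F)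
Why: Sulfonylhydrazone condensation under neutral conditions, which avoids the alkoxide that would cleave the strained ketone; the N-triftosyl group is chosen because its anion releases the diazo compound below 0 °C (Bamford–Stevens).

**Step 3**
Reactants: 7 4,6-dimethoxybenzofuran-3(2H)-one
Product: 8 tert-butyl[(4,6-dimethoxy-1-benzofuran-3-yl)oxy]dimethylsilane
Conditions: TBSOTf, Et3N, CH2Cl2, 0 °C
Reagents that add atoms: tert-butyldimethylsilyl trifluoromethanesulfonate (CC(C)(C)[Si](C)(C)OS(=O)(=O)C(F)(F)F)
Why: Soft enolisation with O-silylation (silyl enol ether formation), driven to oxygen because the product is an aromatic benzofuran.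

**Step 4**
Reactants: 6 N'-(4,5-dimethoxybicyclo[4.2.0]octa-1,3,5-trien-7-ylidene)-2-(trifluoromethyl)benzenesulfonohydrazide; 8 tert-butyl[(4,6-dimethoxy-1-benzofuran-3-yl)oxy]dimethylsilane
Product: 11 (S)-4,5,5',7'-tetramethoxyspiro[bicyclo[4.2.0]octa-1,3,5-triene-7,3'-chroman]-4'-one, via diazoalkane 9 (not isolated), via siloxycyclopropane 10 (not isolated)
Conditions: 6, NaH, CH2Cl2, −40 °C; added slowly to 8, Rh2(S-PTAD)4 (1 mol %), CH2Cl2, −40 → 0 °C; then CF3CO2H, 0 °C
Reagents that add atoms: none
Why: Proposed new method: NaH converts 6 into its sodium salt, which loses sulfinate (Bamford–Stevens) to give diazoalkane 9; Rh(II) turns 9 into a benzocyclobutenylidene complex that cannot escape by 1,2-hydride shift (this would give a benzocyclobutadiene) and is captured by the most nucleophilic π-bond of 8, the C2=C3 enol ether, to give the dearomatised siloxycyclopropane 10, whose protonolysis by CF3CO2H at C2 cleaves the former furan C2–C3 bond, turns C–OSi into the C4 ketone and so widens the five-membered furan ring to the six-membered pyranone with the carbene carbon as C3. The closest known reaction types are the Rh(II)-carboxylate-catalysed enantioselective cyclopropanation of benzofurans and silyl enol ethers with aryl-substituted carbenes generated in situ from sulfonylhydrazones, and the one-carbon ring expansion of silyl enol ethers through carbene adducts with acid opening of the siloxycyclopropane. The cyclopropane closes by an asynchronous [2+1] cycloaddition (C2 bonds first, then C3); the pyranone is not closed by cyclisation but arises by scission of the ring-fusion bond of the 2-oxabicyclo[3.1.0]hexane. The single stereocentre (spiro C3) is set in the carbene transfer: the chiral carboxylate ligands choose the face of the benzofuran, and the arene arm of the carbene should take the exo position because in the endo position its peri-methoxy group would press on the benzofuran; no bond to this carbon is broken afterwards. Two selectivities are needed: attack at the enol ether and not at the arenes, secured by the silyloxy donor, and protonation at C2–H and not at the quaternary spiro carbon, secured by the preference of acids to open cyclopropanols at the less substituted carbon (fluoride or base is avoided because it would open towards the benzylic carbanion and return a 2-substituted benzofuranone).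

**Compound list**
1 | 4-bromo-1,2-dimethoxybenzene | COc1ccc(Br)cc1OC | starting material
2 | 1,1-dimethoxyethene | C=C(OC)OC | starting material
3 | 3,4-dimethoxybenzyne (1,2-didehydro-3,4-dimethoxybenzene) | COC1=C(OC)C#CC=C1 | intermediate
4 | 4,5,7,7-tetramethoxybicyclo[4.2.0]octa-1,3,5-triene (dimethyl ketal of 5) | COc1ccc2CC(OC)(OC)c2c1OC | intermediate
5 | 4,5-dimethoxybicyclo[4.2.0]octa-1,3,5-trien-7-one (ketone carbon on the ring carbon next to C–OMe) | COc1ccc2CC(=O)c2c1OC | intermediate
6 | N'-(4,5-dimethoxybicyclo[4.2.0]octa-1,3,5-trien-7-ylidene)-2-(trifluoromethyl)benzenesulfonohydrazide (C=N geometry not defined) | COc1ccc2CC(=NNS(=O)(=O)c3ccccc3C(F)(F)F)c2c1OC | intermediate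
7 | 4,6-dimethoxybenzofuran-3(2H)-one | COc1cc(OC)c2C(=O)COc2c1 | starting material
8 | tert-butyl[(4,6-dimethoxy-1-benzofuran-3-yl)oxy]dimethylsilane | COc1cc(OC)c2c(O[Si](C)(C)C(C)(C)C)coc2c1 | intermediate
9 | 7-diazo-4,5-dimethoxybicyclo[4.2.0]octa-1,3,5-triene | COc1ccc2CC(=[N+]=[N-])c2c1OC | intermediate
10 | siloxycyclopropane: cyclopropane fused across C2–C3 of 8 (C3 keeps OTBS, C2 keeps H), third carbon is spiro C7 of 4,5-dimethoxybenzocyclobutene; arene arm exo (anti to the dihydrofuran ring, on the side of OTBS and H), CH2 arm endo; absolute configuration as in the SMILES | COc1cc(OC)c2c(c1)O[C@@H]3[C@@]2(O[Si](C)(C)C(C)(C)C)[C@]34Cc5ccc(OC)c(OC)c54 | intermediate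
11 | (S)-4,5,5',7'-tetramethoxyspiro[bicyclo[4.2.0]octa-1,3,5-triene-7,3'-chroman]-4'-one | COc1cc(OC)c2c(c1)OC[C@@]1(Cc3ccc(OC)c(OC)c31)C2=O | target

**Count.** Total steps: 4. Longest linear sequence: 3 (steps 1, 2, 4).

**Steps most likely to fail**

1. Step 4 (Proposed new method). What may go wrong: insufficient facial or endo/exo control in the carbene transfer, which lowers the enantiomeric purity; loss of the diazo compound to azine formation; or protonolysis of the exocyclic instead of the ring-fusion cyclopropane bond, which gives no ring expansion. Fallback with known chemistry, setting out from 8 and coming back at 11: the same furan-to-pyranone expansion is done with dibromocarbene (CHBr3, KOt-Bu, hexane, −20 °C to rt), the dibromocyclopropane opening with loss of bromide and silyl group to 3-bromo-5,7-dimethoxy-4H-chromen-4-one F1. Suzuki–Miyaura coupling with (6-chloro-2,3-dimethoxyphenyl)boronic acid (Pd(dppf)Cl2, K2CO3, dioxane–H2O, 80 °C) should give 3-(6-chloro-2,3-dimethoxyphenyl)-5,7-dimethoxy-4H-chromen-4-one F2. Conjugate reduction (L-Selectride, THF, −78 °C) gives racemic 3-(6-chloro-2,3-dimethoxyphenyl)-5,7-dimethoxychroman-4-one F3. Enantioselective phase-transfer methylation (MeI, N-(9-anthracenylmethyl) cinchona ammonium salt of the pseudoenantiomeric series that delivers the S ketone, 50% aq KOH, toluene, −20 °C) sets the quaternary centre in (S)-3-(6-chloro-2,3-dimethoxyphenyl)-5,7-dimethoxy-3-methylchroman-4-one F4. Pd(0)-catalysed C(sp3)–H arylation of the C3 methyl group (Pd(OAc)2, P(t-Bu)3·HBF4, K2CO3, DMF, 140 °C) closes the four-membered ring without touching the stereocentre and returns to 11.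

2. Step 1. What may go wrong: capture of the aryne by amide instead of the ketene acetal, or partial elimination towards the other ortho position, which gives the regioisomeric 4,5-dimethoxyaryne. Fallback, setting out from 1 and coming back at 5, with the regiochemistry fixed by the position of the halogen: directed lithiation of 1 between Br and OMe (LDA, THF, −78 °C) and formylation (DMF) gives 6-bromo-2,3-dimethoxybenzaldehyde F5. Corey–Chaykovsky methylenation (Me3S+ I−, NaH, DMSO–THF) gives 2-(6-bromo-2,3-dimethoxyphenyl)oxirane F6. Bromine–lithium exchange (n-BuLi, MgBr2, THF, −78 °C) with 4-exo attack of the aryl anion on the epoxide CH2 gives 4,5-dimethoxybicyclo[4.2.0]octa-1,3,5-trien-7-ol F7. Oxidation (Dess–Martin periodinane, CH2Cl2) returns to 5.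

3. Step 2. What may go wrong: addition of the nitrogen nucleophile followed by C–C scission of the strained four-membered ketone instead of dehydration to the hydrazone. Fallback, setting out from 4 and coming back at 6: the acid hydrolysis of step 1 is omitted, ketal 4 is isolated and exchanged directly with the sulfonyl hydrazide (PPTS cat., MeOH, 40 °C). This runs through the oxocarbenium ion and not through a tetrahedral alkoxide on the strained ring; no new compound is made.

**Further compounds**
F1 | step 4 | 3-bromo-5,7-dimethoxy-4H-chromen-4-one | COc1cc(OC)c2c(c1)OC=C(Br)C2=O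
F2 | step 4 | 3-(6-chloro-2,3-dimethoxyphenyl)-5,7-dimethoxy-4H-chromen-4-one | COc1cc(OC)c2c(c1)OC=C(c1c(Cl)ccc(OC)c1OC)C2=O
F3 | step 4 | rac-3-(6-chloro-2,3-dimethoxyphenyl)-5,7-dimethoxychroman-4-one | COc1cc(OC)c2c(c1)OCC(c1c(Cl)ccc(OC)c1OC)C2=O
F4 | step 4 | (S)-3-(6-chloro-2,3-dimethoxyphenyl)-5,7-dimethoxy-3-methylchroman-4-one | COc1cc(OC)c2c(c1)OC[C@](C)(c1c(Cl)ccc(OC)c1OC)C2=O
F5 | step 1 | 6-bromo-2,3-dimethoxybenzaldehyde | COc1ccc(Br)c(C=O)c1OC
F6 | step 1 | 2-(6-bromo-2,3-dimethoxyphenyl)oxirane (racemic) | COc1ccc(Br)c(C2CO2)c1OC
F7 | step 1 | 4,5-dimethoxybicyclo[4.2.0]octa-1,3,5-trien-7-ol (racemic) | COc1ccc2CC(O)c2c1OC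
F0 | step 2 | none | none
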